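## Retrosynthetic overview
1. (+)-Isolariciresinol comes from LiAlH4 reduction of the all-trans dimethyl 1-aryltetralin-2,3-dicarboxylate. C2 and C3 are set thermodynamically (all-equatorial), with C1 as the only non-epimerisable anchor.
2. That diester comes from a (1S,2S)-cis-1-aryl-1,2-dihydronaphthalene by hydrogenation (which also removes both benzyl groups) and methanolysis of the auxiliary.
3. Key step: the carbocycle is made by a photochemical conrotatory 6π-electrocyclisation/[1,5]-H shift of an axially chiral (E,E)-bis(benzylidene)succinate locked in an eight-membered prolinol amide–ester. Axial-to-central chirality transfer sets C1. No benzylic cation, Friedel–Crafts closure or dibenzylbutyrolactone is used.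
4. The diene comes from symmetric (E,E)-bis(benzylidene)succinic acid, made from two O-benzylvanillin units and diethyl succinate by two Stobbe condensations. Both aryl groups are identical, so either ring-closure mode converges on the same product.
5. Ring order: temporary anhydride, then temporary eight-membered auxiliary ring, then the tetralin carbocycle, then excision of the auxiliary ring.

The enantiomer of prolinol that enforces the M helix (negative C1=C2–C3=C4 dihedral), and so leads to (1S,2S)-9, is used in Step 5.
Tetralin numbering is used throughout: C1 bears the aryl group, C2 and C3 bear the carbonyl or CH2OH groups, and C4 is CH2. Handle compounds 5, 6 and 8 under amber light.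

## Route

**Step 1**
Reactants: 1, 4-(benzyloxy)-3-methoxybenzaldehyde (O-benzylvanillin); 2, diethyl succinate
Product: 3, (E)-4-[4-(benzyloxy)-3-methoxyphenyl]-3-(ethoxycarbonyl)but-3-enoic acid
Conditions: NaOEt, EtOH, reflux; then aq. HCl
Reagents that add atoms: none beyond 1 and 2
Why: Stobbe condensation, in which the succinate enolate adds to the non-enolisable aldehyde, the alkoxide lactonises onto the distal ester, and E1cB opening gives the half-ester with the aryl group trans to CO2Et (E); no stereocentre is formed.

**Step 2**
Reactants: 3
Product: 4, diethyl (E)-2-[4-(benzyloxy)-3-methoxybenzylidene]succinate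
Conditions: EtOH, cat. H2SO4, reflux
Reagents that add atoms: ethanol, CCO
Why: Fischer esterification restores the ester-flanked CH2 needed for a second Stobbe reaction, and the aryl benzyl ether and enoate are inert to catalytic acid.

**Step 3**
Reactants: 4; 1 (second equivalent)
Product: 5, (2E,3E)-2,3-bis[4-(benzyloxy)-3-methoxybenzylidene]succinic acid
Conditions: NaOEt, EtOH, reflux; then 2 M NaOH, reflux; HCl; recrystallise the (E,E) isomer
Reagents that add atoms: hydroxide/water, [Na+].[OH-] (O of the second CO2H)
Why: A second Stobbe condensation at the remaining CH2 followed by saponification places each aryl trans to its own carboxyl, which is the geometry that puts the aryl ring cis to the other alkene as the electrocyclisation requires.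

**Step 4**
Reactants: 5
Product: 6, (3E,4E)-3,4-bis[4-(benzyloxy)-3-methoxybenzylidene]dihydrofuran-2,5-dione (a fulgide)
Conditions: Ac2O, 80 °C, dark
Reagents that add atoms: none
Why: Cyclodehydration of the 1,4-diacid to the five-membered anhydride (standard fulgide formation) runs well below the temperature of thermal electrocyclisation and keeps the E,E geometry.

**Step 5**
Reactants: 6; 7, pyrrolidin-2-ylmethanol (prolinol) of the appropriate handedness
Product: 8, the eight-membered cyclic amide–ester (ring N–C(=O)–C(=CHAr)–C(=CHAr)–C(=O)–O–CH2–CH, fused to the pyrrolidine; a pyrrolo[2,1-c][1,4]oxazocine-dione) with both alkenes E and an M-configured diene axis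
Conditions: 7, CH2Cl2, 0 °C to rt; then dilute to 2 mM, EDC·HCl, DMAP, rt; then PhMe, 90 °C (atropisomer equilibration)
Reagents that add atoms: none beyond 7
Why: Chemoselective aminolysis of the symmetric anhydride is followed by Steglich-type lactonisation of the hydroxy acid, which is helped by the twisted s-cis diene holding the two carbonyls gauche, and the prolinol stereocentre biases the C2–C3 axis to one atropisomer on heating.

**Step 6 (key step)**
Reactants: 8
Product: 9, (1S,2S)-cis-7-(benzyloxy)-1-[4-(benzyloxy)-3-methoxyphenyl]-6-methoxy-1,2-dihydronaphthalene-2,3-dicarboxylic acid as its cyclic C2-amide/C3-ester with prolinol. The other closure mode gives the C2-ester/C3-amide isomer with the same 1S,2S configuration, and both converge to 11 in Step 8.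
Conditions: hν (medium-pressure Hg, Pyrex, λ > 300 nm), degassed MeCN (3 mM), FEP flow coil, 25 °C
Reagents that add atoms: none
Why: Photochemical conrotatory 6π-electrocyclisation of the aryl–diene hexatriene (fulgide-type) occurs at the less hindered ortho carbon (para to OMe); the M helix places the benzylidene carbon over the arene so that C1 forms as S, and the thermal suprafacial [1,5]-H shift from C8a to C2 rearomatises and delivers H2 on the face of H1, giving 1,2-cis (2S).

**Step 7**
Reactants: 9
Product: 10, (1S,2S,3R)-all-cis-7-hydroxy-1-(4-hydroxy-3-methoxyphenyl)-6-methoxy-1,2,3,4-tetrahydronaphthalene-2,3-dicarboxylic acid as its cyclic C2-amide/C3-ester with prolinol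
Conditions: H2 (3 atm), 10% Pd/C, MeOH–EtOAc, rt
Reagents that add atoms: none (hydrogen only)
Why: Heterogeneous syn-hydrogenation of the C3=C4 enoate occurs from the face bearing H1 and H2 (anti to the C1 aryl and C2 carbonyl), setting C3 as R, and both aryl benzyl ethers are hydrogenolysed in the same operation; C3 selectivity is not critical because it is re-equilibrated in Step 9.

**Step 8**
Reactants: 10
Product: 11, dimethyl (1S,2S,3R)-7-hydroxy-1-(4-hydroxy-3-methoxyphenyl)-6-methoxy-1,2,3,4-tetrahydronaphthalene-2,3-dicarboxylate (all-cis); 7·HCl is recovered
Conditions: 3 M HCl in MeOH (AcCl/MeOH), reflux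
Reagents that add atoms: methanol, CO (two OMe groups)
Why: Acid-catalysed transesterification frees the prolinol OH, which triggers the N→O acyl shift typical of β-hydroxy tertiary amides (five-membered tetrahedral intermediate, driven by ammonium formation), and a second transesterification releases the auxiliary; C1 is not acid-labile.

**Step 9**
Reactants: 11
Product: 12, dimethyl (1S,2R,3R)-7-hydroxy-1-(4-hydroxy-3-methoxyphenyl)-6-methoxy-1,2,3,4-tetrahydronaphthalene-2,3-dicarboxylate (1,2-trans, 2,3-trans)
Conditions: NaOMe (6 equiv), MeOH, reflux, Ar; then AcOH, 0 °C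
Reagents that add atoms: none (methoxide exchange is degenerate)
Why: Thermodynamic epimerisation through the ester enolates funnels the mixture to the all-equatorial trans,trans isomer, so only C2 must invert (S to R), while the C1–H (diarylmethine, not α to a carbonyl) is untouched and fixes the absolute series.

**Step 10**
Reactants: 12
Product: 13, (+)-isolariciresinol, (1S,2R,3R) in tetralin numbering, equivalent to (6R,7R,8S) in the naphthalen-2-ol name
Conditions: LiAlH4 (8 equiv), THF, 0 °C to reflux; Rochelle salt/dilute HCl work-up
Reagents that add atoms: none (hydride only)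
Why: LiAlH4 reduces both esters to primary alcohols, with the phenols simply consuming reagent as aluminium phenoxides, and reduction is much faster than enolisation, so the 1S,2R,3R configuration is retained.

## Compound list
1 | 4-(benzyloxy)-3-methoxybenzaldehyde | COc1cc(C=O)ccc1OCc1ccccc1 | starting material
2 | diethyl succinate | CCOC(=O)CCC(=O)OCC | starting material
3 | (E)-Stobbe half-ester | CCOC(=O)/C(CC(=O)O)=C/c1ccc(OCc2ccccc2)c(OC)c1 | intermediate
4 | diethyl (E)-benzylidenesuccinate | CCOC(=O)/C(CC(=O)OCC)=C/c1ccc(OCc2ccccc2)c(OC)c1 | intermediate
5 | (E,E)-bis(benzylidene)succinic acid | OC(=O)/C(=C/c1ccc(OCc2ccccc2)c(OC)c1)C(=C/c1ccc(OCc2ccccc2)c(OC)c1)\C(=O)O | intermediate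
6 | (E,E)-fulgide anhydride | O=C1/C(=C/c2ccc(OCc3ccccc3)c(OC)c2)C(=C/c2ccc(OCc3ccccc3)c(OC)c2)\C(=O)O1 | intermediate
7 | pyrrolidin-2-ylmethanol (one enantiomer; auxiliary stereochemistry not shown in 7–10) | OCC1CCCN1 | starting material
8 | prolinol-bridged eight-membered amide–ester, E,E, M axis (axis not encodable in SMILES) | O=C1/C(=C/c3ccc(OCc4ccccc4)c(OC)c3)C(=C/c3ccc(OCc4ccccc4)c(OC)c3)\C(=O)OCC2CCCN12 | intermediate
9 | (1S,2S)-cis-1-aryl-1,2-dihydronaphthalene amide–ester | COc1cc2C=C3C(=O)OCC4CCCN4C(=O)[C@H]3[C@H](c2cc1OCc1ccccc1)c1ccc(OCc2ccccc2)c(OC)c1 | intermediate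
10 | (1S,2S,3R)-all-cis tetralin amide–ester, free phenols | COc1cc2C[C@H]3C(=O)OCC4CCCN4C(=O)[C@H]3[C@H](c2cc1O)c1ccc(O)c(OC)c1 | intermediate
11 | dimethyl (1S,2S,3R)-all-cis diester | COc1cc([C@H]2c3cc(O)c(OC)cc3C[C@@H](C(=O)OC)[C@H]2C(=O)OC)ccc1O | intermediate
12 | dimethyl (1S,2R,3R)-all-trans diester | COc1cc([C@H]2c3cc(O)c(OC)cc3C[C@@H](C(=O)OC)[C@@H]2C(=O)OC)ccc1O | intermediate
13 | (+)-isolariciresinol | COc1cc([C@H]2c3cc(O)c(OC)cc3C[C@@H](CO)[C@@H]2CO)ccc1O | target

## Summary
Total steps: 10. Longest linear sequence: 10 (1 + 2 to 13).
Stereocentres: C1 is set in Step 6, C3 in Step 7 (confirmed thermodynamically in Step 9), and C2 in Step 9.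

Steps most likely to fail:
1. **Step 6.** Risks are incomplete axial-to-central transfer, closure at the ortho carbon next to OMe, secondary photolysis, and aromatisation by trace O2. Fallback: abandon the electrocyclisation for an intermolecular o-quinodimethane Diels–Alder. Photoenolise [5-(benzyloxy)-4-methoxy-2-methylphenyl][4-(benzyloxy)-3-methoxyphenyl] ketone in the presence of a chiral fumarate such as the bis-(S)-methyl lactate ester. Remove the C1 carbinol by ionic or catalytic deoxygenation, then rejoin the route at the epimerisation/LiAlH4 endgame.
2. **Step 5.** Risks are oligomerisation during the eight-membered closure and a poor atropisomer ratio. Fallback: reverse the polarity of ring closure. Isolate the hydroxy-amide acid and form the C–O bond by activating the alcohol (intramolecular Mitsunobu, or mesylate with Cs2CO3 carboxylate alkylation) instead of activating the hindered acid.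
3. **Step 8.** The hindered tertiary amide may resist solvolysis. Fallback: remove the auxiliary reductively. Open the lactone with NaOMe/MeOH, reduce the amide to the aldehyde with Cp2Zr(H)Cl, epimerise C2 at the aldehyde stage with DBU, then reduce the aldehyde and ester together with LiAlH4. This replaces Steps 8–10.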